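A direct plan would carry the side chain as the α-methyl aldehyde A1, join it to C5 of a preformed O-allyl 3-methyltetronate A2 by a vinylogous aldol addition to give A3, dehydrate to the E-ylidene tetronate A4, and finish by deallylation and O-stearoylation (numbering: ring O1, C2, C3, C4, C5; exocyclic C6; stereocentre C7). Its weakest steps would be:
- the aldol union, because an open transition state would not fix the C5/C6 relative configuration;
- the dehydration, because the E geometry would rest on a strictly concerted anti elimination, and any E1cB leakage through the furanolate would give the more stable Z isomer;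
- the assembly of A1 by sulfone alkylation, desulfonylation and protecting-group steps, which would add length without complexity.

The exocyclic enol-lactone alkene C5=C6 is traced back to a triple bond: ynoate 11, whose ester carbon is already C4 and whose propargylic carbon is the stereocentre C7. Palladium-catalysed cis-hydrostannation and iodinolysis put H on C6 and I on C5 with C7 cis to C4, so the E geometry follows from the mechanism of a syn addition and not from the conformation of an elimination. O1 is then attached by copper-mediated C–O coupling with retention, and the tetronate ring is closed last, at C3–C4, by Dieckmann condensation and acylated in the same flask. The chain and C7 come from farnesyl chloride by allylic oxidation and directed asymmetric hydrogenation, so no aldol, dehydration, sulfone or protecting-group step remains.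

Key step: step 8

Assumption: the sense of induction in step 4 is taken from the geraniol model of the BINAP–ruthenium hydrogenation (face selection through the CH2OH–C=C unit), which predicts the 2S alcohol with the (S)-ligand; it would be checked on the first batch and the antipodal ligand used if needed.

Step 1
Reactants: 1 furan-3-ylmethanol
Product: 2 3-(chloromethyl)furan
Conditions: SOCl2 (1.1 equiv), pyridine (1.1 equiv), Et2O, 0 °C
Reagents that add atoms: thionyl chloride, O=S(Cl)Cl
Why: Chlorodehydroxylation through the chlorosulfite, with pyridine as acid scavenger, should give the furylmethyl chloride without acid damage to the furan.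

Step 2
Reactants: 2 3-(chloromethyl)furan; 3 (2E,6E)-1-chloro-3,7,11-trimethyldodeca-2,6,10-triene (farnesyl chloride)
Product: 5 3-[(3E,7E)-4,8,12-trimethyltrideca-3,7,11-trien-1-yl]furan, via (furan-3-ylmethyl)magnesium chloride 4 (not isolated)
Conditions: 2 (1.3 equiv), Mg, THF, 0 °C to rt (dilute); then 3, Li2CuCl4 (3 mol %), THF, 0 °C
Reagents that add atoms: none
Why: Copper-catalysed Grignard–allylic chloride cross-coupling (Kochi type) should substitute at the primary α-carbon with retention of the E alkene, so that chain carbons C6–C17 with both E-trisubstituted alkenes are bought in one piece.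

Step 3
Reactants: 5 3-[(3E,7E)-4,8,12-trimethyltrideca-3,7,11-trien-1-yl]furan
Product: 6 (2E,6E,10E)-13-(furan-3-yl)-2,6,10-trimethyltrideca-2,6,10-trien-1-ol
Conditions: SeO2 (0.3 equiv), t-BuOOH (2.5 equiv), salicylic acid (0.1 equiv), CH2Cl2, 0 °C to rt
Reagents that add atoms: tert-butyl hydroperoxide, CC(C)(C)OO (terminal oxidant; the oxygen is relayed by SeO2, O=[Se]=O)
Why: Catalytic SeO2/t-BuOOH allylic oxidation (ene reaction, then [2,3]-sigmatropic shift) should hydroxylate the E-methyl of the terminal, least hindered trisubstituted alkene; this carbon becomes C6.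

Step 4
Reactants: 6 (2E,6E,10E)-13-(furan-3-yl)-2,6,10-trimethyltrideca-2,6,10-trien-1-ol
Product: 7 (2S,6E,10E)-13-(furan-3-yl)-2,6,10-trimethyltrideca-6,10-dien-1-ol
Conditions: Ru(OAc)2[(S)-BINAP] (1 mol %), H2 (30 atm), MeOH, 25 °C
Reagents that add atoms: none
Why: Noyori hydroxyl-directed asymmetric hydrogenation reduces only the alkene that can bind ruthenium through the allylic alkoxide, so the two remote alkenes and the furan should stay, and the stereocentre C7 is set by the chiral diphosphine, which selects the alkene face (catalyst control).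

Step 5
Reactants: 7 (2S,6E,10E)-13-(furan-3-yl)-2,6,10-trimethyltrideca-6,10-dien-1-ol
Product: 8 (2S,6E,10E)-13-(furan-3-yl)-2,6,10-trimethyltrideca-6,10-dienal
Conditions: Dess–Martin periodinane (1.2 equiv), CH2Cl2, 0 °C to rt; cold Na2S2O3/NaHCO3 work-up; used at once
Reagents that add atoms: none
Why: Dess–Martin oxidation is non-basic, so the α-methyl aldehyde should form without epimerisation and is taken on crude.

Step 6
Reactants: 8 (2S,6E,10E)-13-(furan-3-yl)-2,6,10-trimethyltrideca-6,10-dienal
Product: 9 3-[(3E,7E,12S)-14,14-dibromo-4,8,12-trimethyltetradeca-3,7,13-trien-1-yl]furan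
Conditions: CBr4 (2 equiv), PPh3 (4 equiv), 2,6-lutidine (2 equiv), CH2Cl2, 0 °C
Reagents that add atoms: tetrabromomethane, BrC(Br)(Br)Br
Why: Ramirez dibromo-olefination (first stage of the Corey–Fuchs sequence) is a Wittig reaction of Ph3P=CBr2 under non-basic conditions, so the α-stereocentre should be kept; the new carbon becomes C5.

Step 7
Reactants: 9 3-[(3E,7E,12S)-14,14-dibromo-4,8,12-trimethyltetradeca-3,7,13-trien-1-yl]furan
Product: 11 methyl (4S,8E,12E)-15-(furan-3-yl)-4,8,12-trimethylpentadeca-8,12-dien-2-ynoate, via lithium acetylide 10 (not isolated)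
Conditions: n-BuLi (2.1 equiv), THF, −78 °C, 1 h; then ClCO2Me (1.5 equiv), −78 to −20 °C; NH4Cl quench at −78 °C
Reagents that add atoms: methyl chloroformate, COC(=O)Cl
Why: Second stage of the Corey–Fuchs reaction (bromine–lithium exchange, Fritsch–Buttenberg–Wiechell 1,2-shift, deprotonation) gives the lithium acetylide, which is C-acylated by the chloroformate; the ester carbon is C4 and the propargylic stereocentre is not deprotonated at −78 °C.

Step 8
Reactants: 11 methyl (4S,8E,12E)-15-(furan-3-yl)-4,8,12-trimethylpentadeca-8,12-dien-2-ynoate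
Product: 13 methyl (2E,4S,8E,12E)-15-(furan-3-yl)-2-iodo-4,8,12-trimethylpentadeca-2,8,12-trienoate, via α-stannyl enoate 12 (not isolated)
Conditions: Pd(PPh3)4 (3 mol %), Bu3SnH (1.15 equiv, slow addition), THF, 0 °C to rt; then I2 (1.2 equiv), 0 °C, dark; Na2S2O3 work-up
Reagents that add atoms: iodine, II
Why: Bu3SnH adds oxidatively to zerovalent palladium, the triple bond inserts into Pd–H in a syn fashion with hydride delivered to the β-carbon C6 and palladium to the α-carbon C5, and reductive elimination forms C5–Sn, so that H and Sn are cis and C7 is cis to the ester carbon C4; iodine then replaces tin at C5 by ipso substitution with retention. The closest known reaction type is the palladium-catalysed hydrostannation of alkynoates to (E)-2-stannyl-2-alkenoates, followed by iododestannylation. No ring is closed here (the tetronate ring is closed in step 10) and no stereocentre is created: the element that is set is the geometry of the future exocyclic C5=C6 bond, fixed by the syn addition, while the propargylic stereocentre C7 is untouched because no bond to it is made or broken. The step needs α-regioselectivity and no E/Z leakage: the polarisation of the ynoate and the branched C7 next to C6 both send tin to C5, and slow hydride addition, low temperature and exclusion of light should keep the kinetic isomer, in which I at C5 lies trans to C7 exactly as O1 does in the target.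

Step 9
Reactants: 13 methyl (2E,4S,8E,12E)-15-(furan-3-yl)-2-iodo-4,8,12-trimethylpentadeca-2,8,12-trienoate
Product: 14 methyl (2E,4S,8E,12E)-15-(furan-3-yl)-4,8,12-trimethyl-2-(propanoyloxy)pentadeca-2,8,12-trienoate
Conditions: EtCO2Cs (2 equiv), CuI (10 mol %), 3,4,7,8-tetramethyl-1,10-phenanthroline (20 mol %), 4 Å molecular sieves, toluene, 60 °C, dark
Reagents that add atoms: caesium propanoate, CCC(=O)[O-].[Cs+]
Why: Ullmann-type copper-catalysed C–O coupling of an alkenyl iodide with a carboxylate (oxidative addition of the activated C5–I bond to monovalent copper, reductive elimination from trivalent copper) should attach O1 to C5 with retention of the alkene geometry and give the E enol ester, which already holds O1, C2, C3 and the C3 methyl group.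

Step 10
Reactants: 14 methyl (2E,4S,8E,12E)-15-(furan-3-yl)-4,8,12-trimethyl-2-(propanoyloxy)pentadeca-2,8,12-trienoate; 15 octadecanoyl chloride (stearoyl chloride)
Product: 17 (2E)-2-[(2S,6E,10E)-13-(furan-3-yl)-2,6,10-trimethyltrideca-6,10-dien-1-ylidene]-4-methyl-5-oxo-2,5-dihydrofuran-3-yl octadecanoate (target), via lithium tetronate 16 (not isolated)
Conditions: LiN(SiMe3)2 (2.2 equiv), THF, −78 to −30 °C; then 15 (3 equiv), −78 to 0 °C
Reagents that add atoms: none
Why: Dieckmann (intramolecular Claisen) condensation, in which the propanoate enolate carbon C3 attacks the methyl ester carbon C4 in a 5-exo-trig closure and methoxide leaves, closes the tetronate ring last; the lithium tetronate is then O-acylated at O4 because C3 carries the methyl group, and neither the C5=C6 geometry nor C7 takes part.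

Compound list
1 | furan-3-ylmethanol | OCc1ccoc1 | starting material
2 | 3-(chloromethyl)furan | ClCc1ccoc1 | intermediate
3 | (2E,6E)-1-chloro-3,7,11-trimethyldodeca-2,6,10-triene (farnesyl chloride) | CC(C)=CCC/C(C)=C/CC/C(C)=C/CCl | starting material
4 | (furan-3-ylmethyl)magnesium chloride | Cl[Mg]Cc1ccoc1 | intermediate
5 | 3-[(3E,7E)-4,8,12-trimethyltrideca-3,7,11-trien-1-yl]furan | CC(C)=CCC/C(C)=C/CC/C(C)=C/CCc1ccoc1 | intermediate
6 | (2E,6E,10E)-13-(furan-3-yl)-2,6,10-trimethyltrideca-2,6,10-trien-1-ol | OC/C(C)=C/CC/C(C)=C/CC/C(C)=C/CCc1ccoc1 | intermediate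
7 | (2S,6E,10E)-13-(furan-3-yl)-2,6,10-trimethyltrideca-6,10-dien-1-ol | OC[C@@H](C)CCC/C(C)=C/CC/C(C)=C/CCc1ccoc1 | intermediate
8 | (2S,6E,10E)-13-(furan-3-yl)-2,6,10-trimethyltrideca-6,10-dienal | O=C[C@@H](C)CCC/C(C)=C/CC/C(C)=C/CCc1ccoc1 | intermediate
9 | 3-[(3E,7E,12S)-14,14-dibromo-4,8,12-trimethyltetradeca-3,7,13-trien-1-yl]furan | BrC(Br)=C[C@@H](C)CCC/C(C)=C/CC/C(C)=C/CCc1ccoc1 | intermediate
10 | lithium (3S,7E,11E)-14-(furan-3-yl)-3,7,11-trimethyltetradeca-7,11-dien-1-yn-1-ide | [Li]C#C[C@@H](C)CCC/C(C)=C/CC/C(C)=C/CCc1ccoc1 | intermediate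
11 | methyl (4S,8E,12E)-15-(furan-3-yl)-4,8,12-trimethylpentadeca-8,12-dien-2-ynoate | COC(=O)C#C[C@@H](C)CCC/C(C)=C/CC/C(C)=C/CCc1ccoc1 | intermediate
12 | methyl (2E,4S,8E,12E)-15-(furan-3-yl)-4,8,12-trimethyl-2-(tributylstannyl)pentadeca-2,8,12-trienoate | COC(=O)/C(=C\[C@@H](C)CCC/C(C)=C/CC/C(C)=C/CCc1ccoc1)[Sn](CCCC)(CCCC)CCCC | intermediate
13 | methyl (2E,4S,8E,12E)-15-(furan-3-yl)-2-iodo-4,8,12-trimethylpentadeca-2,8,12-trienoate | COC(=O)/C(I)=C\[C@@H](C)CCC/C(C)=C/CC/C(C)=C/CCc1ccoc1 | intermediate
14 | methyl (2E,4S,8E,12E)-15-(furan-3-yl)-4,8,12-trimethyl-2-(propanoyloxy)pentadeca-2,8,12-trienoate | CCC(=O)O/C(C(=O)OC)=C/[C@@H](C)CCC/C(C)=C/CC/C(C)=C/CCc1ccoc1 | intermediate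
15 | octadecanoyl chloride | CCCCCCCCCCCCCCCCCC(=O)Cl | starting material
16 | lithium (2E)-2-[(2S,6E,10E)-13-(furan-3-yl)-2,6,10-trimethyltrideca-6,10-dien-1-ylidene]-4-methyl-5-oxo-2,5-dihydrofuran-3-olate | [Li+].[O-]C1=C(C)C(=O)O/C1=C/[C@@H](C)CCC/C(C)=C/CC/C(C)=C/CCc1ccoc1 | intermediate
17 | (2E)-2-[(2S,6E,10E)-13-(furan-3-yl)-2,6,10-trimethyltrideca-6,10-dien-1-ylidene]-4-methyl-5-oxo-2,5-dihydrofuran-3-yl octadecanoate | CCCCCCCCCCCCCCCCCC(=O)OC1=C(C)C(=O)O/C1=C/[C@@H](C)CCC/C(C)=C/CC/C(C)=C/CCc1ccoc1 | target

Total steps: 10. Longest linear sequence: 10 steps (1 to 17); 3 and 15 enter as bought materials.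

Steps most likely to fail

Step 9 (copper-catalysed C–O coupling). Reductive homocoupling or protodeiodination of the alkenyl iodide may outrun C–O bond formation, and reversible conjugate addition of carboxylate may erode the alkene geometry. The fallback reverses the polarity at C5 and uses a nucleophilic alkenylboron in an oxidative coupling. Setting out from ynoate 11, copper-catalysed cis-hydroboration (Cu(OAc)2, 1,2-bis(diphenylphosphino)benzene, pinacolborane, THF, rt; hydride to C6, boron to C5) would give methyl (2Z,4S,8E,12E)-15-(furan-3-yl)-4,8,12-trimethyl-2-(4,4,5,5-tetramethyl-1,3,2-dioxaborolan-2-yl)pentadeca-2,8,12-trienoate F1. A Chan–Lam coupling of this boronate with propanoic acid (Cu(OAc)2, pyridine, molecular sieves, air, rt) would form the C5–O1 bond with retention and come back to the route at enol ester 14.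

Step 10 (Dieckmann closure and acylation). The ester enolate may fragment to methylketene and the enolate of the α-keto ester before it cyclises, or the base may deprotonate C7 and erode the stereocentre. The fallback closes the ring at O1–C5 instead of C3–C4. Setting out from iodide 13, acylation of the dianion of propanoic acid (EtCO2H, 2 LiN(i-Pr)2, THF, −78 to −20 °C) by the ester group would give (4E,6S,10E,14E)-17-(furan-3-yl)-4-iodo-2,6,10,14-tetramethyl-3-oxoheptadeca-4,10,14-trienoic acid F2, handled cold as its salt. Copper-catalysed intramolecular O-vinylation of the carboxylate (CuI, N,N′-dimethylethane-1,2-diamine, Cs2CO3, THF, 50 °C) would give (5E)-5-[(2S,6E,10E)-13-(furan-3-yl)-2,6,10-trimethyltrideca-6,10-dien-1-ylidene]-4-hydroxy-3-methylfuran-2(5H)-one F3. O-acylation with 15 (Et3N, CH2Cl2, 0 °C) would come back at target 17.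

Step 4 (asymmetric hydrogenation). Facial selectivity may be insufficient or reversed for this 2-methyl allylic alcohol, or the allylic alcohol may isomerise to the saturated aldehyde. The fallback is a biocatalytic reduction of the enal. Setting out from allylic alcohol 6, MnO2 (CH2Cl2, rt) would give (2E,6E,10E)-13-(furan-3-yl)-2,6,10-trimethyltrideca-2,6,10-trienal F4. Fermenting baker's yeast (glucose, water, 30 °C) would reduce the conjugated C=C bond and then the aldehyde, a reduction type that gives (S)-2-methylalkanols, and return to alcohol 7.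

Further compounds
F1 | step 9 | methyl (2Z,4S,8E,12E)-15-(furan-3-yl)-4,8,12-trimethyl-2-(4,4,5,5-tetramethyl-1,3,2-dioxaborolan-2-yl)pentadeca-2,8,12-trienoate | COC(=O)/C(B1OC(C)(C)C(C)(C)O1)=C\[C@@H](C)CCC/C(C)=C/CC/C(C)=C/CCc1ccoc1
F2 | step 10 | (4E,6S,10E,14E)-17-(furan-3-yl)-4-iodo-2,6,10,14-tetramethyl-3-oxoheptadeca-4,10,14-trienoic acid | CC(C(=O)O)C(=O)/C(I)=C\[C@@H](C)CCC/C(C)=C/CC/C(C)=C/CCc1ccoc1
F3 | step 10 | (5E)-5-[(2S,6E,10E)-13-(furan-3-yl)-2,6,10-trimethyltrideca-6,10-dien-1-ylidene]-4-hydroxy-3-methylfuran-2(5H)-one | OC1=C(C)C(=O)O/C1=C/[C@@H](C)CCC/C(C)=C/CC/C(C)=C/CCc1ccoc1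
F4 | step 4 | (2E,6E,10E)-13-(furan-3-yl)-2,6,10-trimethyltrideca-2,6,10-trienal | O=C/C(C)=C/CC/C(C)=C/CC/C(C)=C/CCc1ccoc1
A1 | direct plan | (2S,6E,10E)-13-(furan-3-yl)-2,6,10-trimethyltrideca-6,10-dienal | O=C[C@@H](C)CCC/C(C)=C/CC/C(C)=C/CCc1ccoc1
A2 | direct plan | 3-methyl-4-(prop-2-en-1-yloxy)furan-2(5H)-one | C=CCOC1=C(C)C(=O)OC1
A3 | direct plan | 5-[(2S,6E,10E)-13-(furan-3-yl)-1-hydroxy-2,6,10-trimethyltrideca-6,10-dien-1-yl]-3-methyl-4-(prop-2-en-1-yloxy)furan-2(5H)-one (mixture at C5 and C1′) | C=CCOC1=C(C)C(=O)OC1C(O)[C@@H](C)CCC/C(C)=C/CC/C(C)=C/CCc1ccoc1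
A4 | direct plan | (5E)-5-[(2S,6E,10E)-13-(furan-3-yl)-2,6,10-trimethyltrideca-6,10-dien-1-ylidene]-3-methyl-4-(prop-2-en-1-yloxy)furan-2(5H)-one | C=CCOC1=C(C)C(=O)O/C1=C/[C@@H](C)CCC/C(C)=C/CC/C(C)=C/CCc1ccoc1
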